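The pyrrole ring is cut so that N1, C2 (with its ester) and C3 (with the tricosyl chain) come from one alpha-amino acid: C2 sits between N1, the ester carbon and the alkene-type carbon C3, exactly the substitution a borono-Mannich reaction creates. One Petasis reaction of glyoxylic acid, allylamine and (pentacos-1-en-2-yl)boronic acid forms N1–C2 and C2–C3 and gives an acyclic diene amino acid whose N-allyl group already carries C4 and C5. The boron partner, a 1,1-disubstituted alkenylboronic acid, comes from 1-bromodocosane and 2,3-dibromopropene. Esterification, ring-closing metathesis (C3=C4) and dehydrogenation then complete the aromatic ring.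

Key step: step 3

Assumption: pyrrole numbering N1, C2 (ester), C3 (tricosyl), C4, C5 is used throughout; the target is achiral, so every intermediate with a C2 stereocentre is carried as the racemate.

Step 1
Reactants: 1 1-bromodocosane; 2 2,3-dibromopropene
Product: 4 2-bromopentacos-1-ene, via docosylmagnesium bromide 3 (not isolated)
Conditions: Mg turnings, THF, 50 °C; then 2 (1.3 equiv), CuBr·SMe2 (5 mol %), THF, 0 °C → rt
Reagents that add atoms: none
Why: Copper-catalysed allylic substitution by a Grignard reagent: SN2 and SN2′ attack on 2 both give the same 2-bromoalk-1-ene, and the vinylic C–Br bond is inert to the Grignard reagent under these conditions.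

Step 2
Reactants: 4 2-bromopentacos-1-ene
Product: 7 (pentacos-1-en-2-yl)boronic acid, via (pentacos-1-en-2-yl)magnesium bromide 5 (not isolated), via diisopropyl (pentacos-1-en-2-yl)boronate 6 (not isolated)
Conditions: Mg turnings, BrCH2CH2Br (cat.), THF, 50 °C; solution added to B(OiPr)3 (2 equiv), THF, −78 °C → rt; 1 M HCl, 0 °C; used without long storage
Reagents that add atoms: triisopropyl borate, CC(C)OB(OC(C)C)OC(C)C; water, O
Why: Magnesium insertion into the vinylic C–Br bond, borylation of the Grignard reagent with a hindered borate (which limits double addition) and acidic hydrolysis is the standard preparation of alkenylboronic acids; the 1,1-disubstituted alkene has no geometry to lose, and metalation above room temperature avoids the poor cold solubility of the C25 chain.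

Step 3
Reactants: 7 (pentacos-1-en-2-yl)boronic acid; 8 glyoxylic acid (charged as its monohydrate); 9 allylamine
Product: 12 racemic 2-(allylamino)-3-methylidenehexacosanoic acid, via 2-(allyliminio)acetate 10 (not isolated), via alkenylboronate ate complex 11 (not isolated)
Conditions: 8 (1.1 equiv), 9 (1.0 equiv), CH2Cl2/(CF3)2CHOH 4:1, rt, 30 min; then 7 (1.2 equiv), rt → 40 °C, 24–48 h
Reagents that add atoms: none
Why: Petasis borono-Mannich reaction: allylamine condenses with glyoxylic acid to the iminium carboxylate 10, an oxygen of 10 binds the boron of 7 to give the tetracoordinate boronate 11, and the alkenyl group then shifts intramolecularly from boron to the iminium carbon, so that N1–C2 and C2–C3 are made in one flask. The closest known reaction type is the three-component synthesis of beta,gamma-unsaturated alpha-amino acids from glyoxylic acid, amines and alkenylboronic acids, alpha-substituted vinylboronic acids included. No ring is closed in this step. The new C2 stereocentre is formed without any controlling element, hence as a racemate, which is acceptable because aromatisation erases it. The selectivity that matters is regiochemical: the carbon that carried boron must become C3, and the ipso transfer inside 11 secures this, placing the tricosyl chain on C3 and leaving the terminal CH2 free for the later metathesis. A second alkylation of the product amine is held back by the near-equimolar stoichiometry and by the hindered, zwitterionic nature of 12, while (CF3)2CHOH is added to speed up transfer from the hindered boronate.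

Step 4
Reactants: 12 racemic 2-(allylamino)-3-methylidenehexacosanoic acid
Product: 13 methyl 2-(allylamino)-3-methylidenehexacosanoate hydrochloride (racemic)
Conditions: SOCl2 (3 equiv), MeOH/CH2Cl2, 0 °C → 45 °C; evaporation
Reagents that add atoms: methanol, CO; thionyl chloride, O=S(Cl)Cl
Why: Fischer esterification with HCl generated in situ from SOCl2 and methanol is the standard route from an alpha-amino acid to its methyl ester hydrochloride; the protonated nitrogen cannot be acylated, and the acidic medium avoids base-induced migration of the C3 methylidene into conjugation with the ester.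

Step 5
Reactants: 13 methyl 2-(allylamino)-3-methylidenehexacosanoate hydrochloride
Product: 14 methyl 3-tricosyl-2,5-dihydro-1H-pyrrole-2-carboxylate hydrochloride (racemic)
Conditions: second-generation Hoveyda–Grubbs catalyst (5 mol %), CH2Cl2 (0.01 M), 40 °C, argon sweep
Reagents that add atoms: none
Why: Ring-closing metathesis of an ammonium salt: protonation keeps the nitrogen lone pair off ruthenium, the catalyst loads on the monosubstituted allyl alkene and closes onto the 1,1-disubstituted alkene to give the five-membered ring with the trisubstituted C3=C4 bond, driven by loss of ethene.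

Step 6
Reactants: 14 methyl 3-tricosyl-2,5-dihydro-1H-pyrrole-2-carboxylate hydrochloride
Product: 16 methyl 3-tricosyl-1H-pyrrole-2-carboxylate, via free-base 3-pyrroline ester 15 (not isolated)
Conditions: sat. aq NaHCO3, CH2Cl2, rt (organic layer dried over Na2SO4, not concentrated); then activated MnO2 (10 equiv), CH2Cl2, rt
Reagents that add atoms: none
Why: Dehydrogenative aromatisation of a 3-pyrroline with activated MnO2 is a known oxidation; the C2–H bond is allylic and alpha to both nitrogen and the ester, and the gain of aromaticity makes the pyrrole the sink while the C2 stereocentre disappears.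

Compound list
1 | 1-bromodocosane | CCCCCCCCCCCCCCCCCCCCCCBr | starting material
2 | 2,3-dibromopropene | C=C(Br)CBr | starting material
3 | docosylmagnesium bromide | CCCCCCCCCCCCCCCCCCCCCC[Mg]Br | intermediate
4 | 2-bromopentacos-1-ene | CCCCCCCCCCCCCCCCCCCCCCCC(=C)Br | intermediate
5 | (pentacos-1-en-2-yl)magnesium bromide | CCCCCCCCCCCCCCCCCCCCCCCC(=C)[Mg]Br | intermediate
6 | diisopropyl (pentacos-1-en-2-yl)boronate | CCCCCCCCCCCCCCCCCCCCCCCC(=C)B(OC(C)C)OC(C)C | intermediate
7 | (pentacos-1-en-2-yl)boronic acid | CCCCCCCCCCCCCCCCCCCCCCCC(=C)B(O)O | intermediate
8 | glyoxylic acid monohydrate | O=CC(=O)O.O | starting material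
9 | allylamine (prop-2-en-1-amine) | C=CCN | starting material
10 | 2-(allyliminio)acetate (iminium carboxylate zwitterion) | C=CC[NH+]=CC(=O)[O-] | intermediate
11 | tetracoordinate boronate: dihydroxy(pentacos-1-en-2-yl)borate bound to the carboxylate oxygen of the N-allyl iminium | CCCCCCCCCCCCCCCCCCCCCCCC(=C)[B-](O)(O)OC(=O)C=[NH+]CC=C | intermediate
12 | 2-(allylamino)-3-methylidenehexacosanoic acid (racemic) | CCCCCCCCCCCCCCCCCCCCCCCC(=C)C(NCC=C)C(=O)O | intermediate
13 | methyl 2-(allylamino)-3-methylidenehexacosanoate hydrochloride (racemic) | CCCCCCCCCCCCCCCCCCCCCCCC(=C)C(NCC=C)C(=O)OC.Cl | intermediate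
14 | methyl 3-tricosyl-2,5-dihydro-1H-pyrrole-2-carboxylate hydrochloride (racemic) | CCCCCCCCCCCCCCCCCCCCCCCC1=CCNC1C(=O)OC.Cl | intermediate
15 | methyl 3-tricosyl-2,5-dihydro-1H-pyrrole-2-carboxylate (racemic free base) | CCCCCCCCCCCCCCCCCCCCCCCC1=CCNC1C(=O)OC | intermediate
16 | methyl 3-tricosyl-1H-pyrrole-2-carboxylate (achiral) | CCCCCCCCCCCCCCCCCCCCCCCc1cc[nH]c1C(=O)OC | target

Total step count: 6
Longest linear sequence: 6 steps (1 → 4 → 7 → 12 → 13 → 14 → 16)

Steps most likely to fail

Step 3. The alkenyl shift within the hindered 1,1-disubstituted boronate may be slow, so that protodeboronation of 7 and a second borono-Mannich reaction at the secondary amine compete. The fallback makes C2–C3 by Grignard addition to an N-acylimine (glycine-cation chemistry) instead of by boron-to-carbon transfer.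
- It sets out from 4, which is converted into the Grignard reagent 5 as in step 2.
- Commercial methyl N-(tert-butoxycarbonyl)glycinate is brominated (NBS, light, PhCF3) to racemic methyl 2-bromo-2-[(tert-butoxycarbonyl)amino]acetate F1.
- Et3N in THF at −78 °C removes HBr to give methyl 2-[(tert-butoxycarbonyl)imino]acetate F2. Reagent 5 should add to its imine carbon and, after quenching with water, give racemic methyl 2-[(tert-butoxycarbonyl)amino]-3-methylidenehexacosanoate F3.
- HCl in dioxane should remove the carbamate to give methyl 2-amino-3-methylidenehexacosanoate hydrochloride F4.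
- Selective mono-N-allylation (allyl bromide 1.0 equiv, LiOH·H2O, 4 Å molecular sieves, DMF, rt) should give methyl 2-(allylamino)-3-methylidenehexacosanoate F5.
- HCl in Et2O converts F5 into 13, where the route is rejoined.

Step 5. The ruthenium carbene may be lost through amine coordination if protonation is incomplete, or the reaction may stall before closure onto the 1,1-disubstituted alkene. The fallback masks nitrogen as a carbamate for the metathesis.
- It sets out from 13. Boc2O and Et3N in THF at 50 °C should give, through the free amine already listed as F5, racemic methyl 2-[allyl(tert-butoxycarbonyl)amino]-3-methylidenehexacosanoate F6.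
- Ring-closing metathesis of this carbamate with second-generation Grubbs catalyst (CH2Cl2, 40 °C) should give racemic 1-tert-butyl 2-methyl 3-tricosyl-2,5-dihydro-1H-pyrrole-1,2-dicarboxylate F7.
- HCl in dioxane should cleave the carbamate and return the route at 14.

Step 2. Magnesium insertion at the vinylic bromide may be incomplete and accompanied by Wurtz-type dimerisation, the borate may take up two alkenyl groups, or the waxy boronic acid may protodeboronate during acidic work-up. The fallback avoids any organomagnesium intermediate.
- It sets out from 4. Miyaura borylation (B2pin2, PdCl2(PPh3)2, PPh3, KOPh, toluene, 50 °C) should give 4,4,5,5-tetramethyl-2-(pentacos-1-en-2-yl)-1,3,2-dioxaborolane F8.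
- Oxidative removal of the pinacol unit (NaIO4, NH4OAc, acetone/THF/H2O, rt) should give 7, where the route is rejoined.

Further compounds
F1 | step 3 | methyl 2-bromo-2-[(tert-butoxycarbonyl)amino]acetate (racemic) | COC(=O)C(Br)NC(=O)OC(C)(C)C
F2 | step 3 | methyl 2-[(tert-butoxycarbonyl)imino]acetate | COC(=O)C=NC(=O)OC(C)(C)C
F3 | step 3 | methyl 2-[(tert-butoxycarbonyl)amino]-3-methylidenehexacosanoate (racemic) | CCCCCCCCCCCCCCCCCCCCCCCC(=C)C(NC(=O)OC(C)(C)C)C(=O)OC
F4 | step 3 | methyl 2-amino-3-methylidenehexacosanoate hydrochloride (racemic) | CCCCCCCCCCCCCCCCCCCCCCCC(=C)C(N)C(=O)OC.Cl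
F5 | step 3 | methyl 2-(allylamino)-3-methylidenehexacosanoate (racemic free base) | CCCCCCCCCCCCCCCCCCCCCCCC(=C)C(NCC=C)C(=O)OC
F6 | step 5 | methyl 2-[allyl(tert-butoxycarbonyl)amino]-3-methylidenehexacosanoate (racemic) | CCCCCCCCCCCCCCCCCCCCCCCC(=C)C(N(CC=C)C(=O)OC(C)(C)C)C(=O)OC
F7 | step 5 | 1-tert-butyl 2-methyl 3-tricosyl-2,5-dihydro-1H-pyrrole-1,2-dicarboxylate (racemic) | CCCCCCCCCCCCCCCCCCCCCCCC1=CCN(C(=O)OC(C)(C)C)C1C(=O)OC
F8 | step 2 | 4,4,5,5-tetramethyl-2-(pentacos-1-en-2-yl)-1,3,2-dioxaborolane | CCCCCCCCCCCCCCCCCCCCCCCC(=C)B1OC(C)(C)C(C)(C)O1
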